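**Retrosynthetic overview**
- Last operations: the C1 carbinol is oxidised and the exocyclic alkene moved into conjugation, after acylation of the C14 primary OH (angelic anhydride) and the C7 OH (Ac2O).
- The seven-membered ring is closed last (C5–C6 bond) by an ester-enolate aldol onto a cyclobutanone, followed by radical removal of the C5 oxygen.
- The cyclobutane and the six-membered ring are formed together by an intramolecular vinylketene–alkene [2+2] of an open-chain C15 dienoic acid; the C1 silyloxy stereocentre steers the alkene face.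
- That acid comes from a B-alkyl Suzuki coupling of fragment A (C9 vinyl iodide acid, from a C5 dienolate and a C4 iodoenal by asymmetric vinylogous aldol) with fragment B (C6 alkene ester, from propanoyl chloride and acrolein by Evans aldol).
- Ring compounds use longipinane numbering: C1 carbonyl, C2=C3 (C12 on C3), C4/C11 bridgeheads, C5 and C10 one-carbon bridges (C15 on C10), C6–C9 four-carbon bridge (C13 methyl and C14 CH2O on C6).

Assumption: the enantiomer is exactly the one written in the SMILES; the oxazolidinone auxiliary, the bisphosphoramide catalyst and Cp2Zr(H)Cl are bought.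

**Route**

Step 1
Reactants: 1 3-methylbut-2-enoic acid
Product: 2 tert-butyl 3-methylbut-2-enoate
Conditions: isobutene, H2SO4 (cat.), CH2Cl2, sealed tube, rt
Reagents that add atoms: isobutene CC(C)=C
Why: Acid-catalysed addition of the carboxylic acid to isobutene gives the tert-butyl ester, which serves only as a carboxyl mask.

Step 2
Reactants: 2 tert-butyl 3-methylbut-2-enoate
Product: 4 tert-butyl[(1-tert-butoxy-3-methylbuta-1,3-dien-1-yl)oxy]dimethylsilane, via lithium dienolate 3 (not isolated)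
Conditions: LDA, THF, −78 °C; then TBSCl, DMPU, −78 °C → rt
Reagents that add atoms: tert-butylchlorodimethylsilane C[Si](C)(Cl)C(C)(C)C
Why: Kinetic γ-deprotonation of the senecioate gives the extended dienolate, which is O-silylated (silyl dienol ether formation).

Step 3
Reactants: 5 but-2-yn-1-ol
Product: 7 (E)-3-iodobut-2-en-1-ol, via bis-zirconocene intermediate 6 (not isolated)
Conditions: Cp2Zr(H)Cl (2.3 equiv), THF, 0 °C → rt; then I2, 0 °C
Reagents that add atoms: iodine [I][I]
Why: Syn-hydrozirconation (Schwartz reagent) puts zirconium on C3, remote from the bulky zirconium alkoxide, and iododezirconation with retention gives the E vinyl iodide.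

Step 4
Reactants: 7 (E)-3-iodobut-2-en-1-ol
Product: 8 (E)-3-iodobut-2-enal
Conditions: Dess–Martin periodinane, CH2Cl2, 0 °C, dark; used at once
Reagents that add atoms: none
Why: Dess–Martin oxidation of the allylic alcohol under neutral conditions keeps the E geometry of the β-iodoenal.

Step 5
Reactants: 4 tert-butyl[(1-tert-butoxy-3-methylbuta-1,3-dien-1-yl)oxy]dimethylsilane; 8 (E)-3-iodobut-2-enal
Product: 9 tert-butyl (2E,5R,6E)-5-hydroxy-7-iodo-3-methylocta-2,6-dienoate
Conditions: SiCl4 (1.1 equiv), Denmark BINAM-derived bisphosphoramide (antipode giving Re-face attack, 2 mol %), iPr2NEt (cat.), CH2Cl2, −78 °C; aq. NaHCO3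
Reagents that add atoms: none
Why: Lewis-base-activated SiCl4 vinylogous Mukaiyama aldol gives exclusive γ-attack through the s-trans dienolate (2E enoate), and the chiral phosphoramide-bound silicon cation directs Re-face attack on the aldehyde, setting C5 as R (the future C1).

Step 6
Reactants: 9 tert-butyl (2E,5R,6E)-5-hydroxy-7-iodo-3-methylocta-2,6-dienoate
Product: 11 (2E,5R,6E)-5-(tert-butyldimethylsilyloxy)-7-iodo-3-methylocta-2,6-dienoic acid (fragment A), via bis-silyl compound 10 (not isolated)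
Conditions: TBSOTf (2.5 equiv), 2,6-lutidine, CH2Cl2, 0 °C → rt; then K2CO3, MeOH/H2O, 0 °C; pH 4 buffer
Reagents that add atoms: tert-butyldimethylsilyl triflate C[Si](C)(OS(=O)(=O)C(F)(F)F)C(C)(C)C
Why: The silyl triflate silylates the alcohol and converts the tert-butyl ester into a silyl ester with loss of isobutene, and mild carbonate hydrolysis then cleaves only the labile silyl ester.

Step 7
Reactants: 12 propanoyl chloride
Product: 13 (4S)-4-benzyl-3-propanoyl-1,3-oxazolidin-2-one
Conditions: (S)-4-benzyl-1,3-oxazolidin-2-one, Et3N, DMAP (cat.), CH2Cl2, 0 °C → rt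
Reagents that add atoms: (S)-4-benzyl-1,3-oxazolidin-2-one O=C1N[C@@H](Cc2ccccc2)CO1
Why: DMAP-catalysed N-acylation attaches the Evans auxiliary.

Step 8
Reactants: 13 (4S)-4-benzyl-3-propanoyl-1,3-oxazolidin-2-one; 14 acrolein
Product: 16 (4S)-4-benzyl-3-[(2S,3R)-3-hydroxy-2-methylpent-4-enoyl]-1,3-oxazolidin-2-one, via boron enolate 15 (not isolated)
Conditions: Bu2BOTf, iPr2NEt, CH2Cl2, −78 → 0 °C; then 14, −78 → 0 °C; pH 7 buffer, MeOH, H2O2
Reagents that add atoms: none
Why: Evans boron aldol reaction, in which the Z-enolate reacts through a chair Zimmerman–Traxler transition state on the face away from the benzyl group to give the syn adduct and set the carbinol (future C7) as R; the α-centre is enolised later.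

Step 9
Reactants: 16 (4S)-4-benzyl-3-[(2S,3R)-3-hydroxy-2-methylpent-4-enoyl]-1,3-oxazolidin-2-one
Product: 17 methyl (2S,3R)-3-hydroxy-2-methylpent-4-enoate
Conditions: NaOMe (0.5 equiv), MeOH, 0 °C, 10 min
Reagents that add atoms: methanol CO
Why: Methoxide-catalysed transesterification at the exocyclic imide carbonyl releases the methyl ester and the auxiliary.

Step 10
Reactants: 17 methyl (2S,3R)-3-hydroxy-2-methylpent-4-enoate
Product: 18 methyl (2S,3R)-2-methyl-3-(triethylsilyloxy)pent-4-enoate (fragment B)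
Conditions: TESCl, imidazole, DMF, 0 °C → rt
Reagents that add atoms: chlorotriethylsilane CC[Si](Cl)(CC)CC
Why: Silylation gives a non-chelating silyl ether, which is needed for the stereochemical course of step 13.

Step 11
Reactants: 18 methyl (2S,3R)-2-methyl-3-(triethylsilyloxy)pent-4-enoate; 11 (2E,5R,6E)-5-(tert-butyldimethylsilyloxy)-7-iodo-3-methylocta-2,6-dienoic acid
Product: 20 (2E,5R,6E,10R,11S)-5-(tert-butyldimethylsilyloxy)-12-methoxy-3,7,11-trimethyl-12-oxo-10-(triethylsilyloxy)dodeca-2,6-dienoic acid, via alkylborane 19 (not isolated)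
Conditions: 9-BBN, THF, rt; then 11, PdCl2(dppf) (5 mol %), AsPh3, Cs2CO3 (4 equiv), DMF/H2O, rt; pH 4 buffer
Reagents that add atoms: none
Why: Anti-Markovnikov hydroboration of the terminal alkene followed by palladium-catalysed B-alkyl Suzuki–Miyaura coupling with the vinyl iodide (present as its caesium carboxylate) proceeds with retention to give the 6E trisubstituted alkene.

Step 12
Reactants: 20 (2E,5R,6E,10R,11S)-5-(tert-butyldimethylsilyloxy)-12-methoxy-3,7,11-trimethyl-12-oxo-10-(triethylsilyloxy)dodeca-2,6-dienoic acid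
Product: 23 methyl (2S,3R)-5-[(1S,4R,5S,7S)-4-(tert-butyldimethylsilyloxy)-7-methyl-2-methylidene-6-oxobicyclo[3.1.1]heptan-7-yl]-2-methyl-3-(triethylsilyloxy)pentanoate, via acid chloride 21 (not isolated), via vinylketene 22 (not isolated)
Conditions: 1-chloro-N,N,2-trimethylprop-1-en-1-amine, CH2Cl2, 0 °C → rt; then syringe-pump addition to Et3N (5 equiv), PhMe, reflux, 0.005 M
Reagents that add atoms: none
Why: Et3N removes a proton from the C3 methyl cis to COCl to give the vinylketene, which undergoes the intramolecular crossed ketene–alkene [2+2] cycloaddition (carbonyl carbon to the CH end, ketene α-carbon to the disubstituted end); the E alkene geometry places the side chain on the carbonyl-bridge side, and the allylic OTBS group takes the outside position away from the C10 methyl so that one alkene face reacts, which sets C4, C10 and C11.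

Step 13
Reactants: 23 methyl (2S,3R)-5-[(1S,4R,5S,7S)-4-(tert-butyldimethylsilyloxy)-7-methyl-2-methylidene-6-oxobicyclo[3.1.1]heptan-7-yl]-2-methyl-3-(triethylsilyloxy)pentanoate
Product: 25 methyl (1R,7R)-1-(tert-butyldimethylsilyloxy)-5-(methoxyoxalyloxy)-7-(triethylsilyloxy)longipin-3(12)-en-14-oate, via lithium aldolate 24 (not isolated)
Conditions: LDA (1.15 equiv), THF, −78 °C; then ClC(O)CO2Me (3 equiv), −78 → −20 °C
Reagents that add atoms: methyl chlorooxoacetate COC(=O)C(Cl)=O
Why: Intramolecular aldol addition of the ester enolate to the non-enolisable cyclobutanone closes the seven-membered ring, A(1,3) strain keeping C7–H in the enolate plane with the non-chelating C7–OTES anti to the forming bond so that C6 is formed with CO2Me trans to the C7 oxygen, while C5 is fixed by the cage and the aldolate is trapped as the methyl oxalate before retro-aldol can occur.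

Step 14
Reactants: 25 methyl (1R,7R)-1-(tert-butyldimethylsilyloxy)-5-(methoxyoxalyloxy)-7-(triethylsilyloxy)longipin-3(12)-en-14-oate
Product: 26 methyl (1R,7R)-1-(tert-butyldimethylsilyloxy)-7-(triethylsilyloxy)longipin-3(12)-en-14-oate
Conditions: Bu3SnH, AIBN, PhMe, reflux
Reagents that add atoms: none
Why: Tin hydride radical deoxygenation of the tertiary methyl oxalate (Dolan–MacMillan variant of the Barton–McCombie reaction) gives a cage-locked cyclobutyl radical that cannot eliminate and takes up hydrogen with the only possible configuration at C5.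

Step 15
Reactants: 26 methyl (1R,7R)-1-(tert-butyldimethylsilyloxy)-7-(triethylsilyloxy)longipin-3(12)-en-14-oate
Product: 27 (1R,7R)-1-(tert-butyldimethylsilyloxy)-7-(triethylsilyloxy)longipin-3(12)-en-14-ol
Conditions: DIBAL-H (4 equiv), CH2Cl2, −78 → 0 °C; Rochelle salt
Reagents that add atoms: none
Why: Hydride reduction of the neopentyl methyl ester gives the primary alcohol while silyl ethers and the alkene are inert.

Step 16
Reactants: 27 (1R,7R)-1-(tert-butyldimethylsilyloxy)-7-(triethylsilyloxy)longipin-3(12)-en-14-ol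
Product: 28 (1R,7R)-1-(tert-butyldimethylsilyloxy)longipin-3(12)-ene-7,14-diol
Conditions: PPTS (cat.), MeOH/CH2Cl2, 0 °C
Reagents that add atoms: none
Why: Acid-catalysed methanolysis removes the triethylsilyl ether selectively in the presence of the secondary tert-butyldimethylsilyl ether.

Step 17
Reactants: 29 angelic acid ((Z)-2-methylbut-2-enoic acid, 2 equiv)
Product: 30 angelic anhydride ((Z)-2-methylbut-2-enoic anhydride)
Conditions: DCC (0.5 equiv), CH2Cl2, 0 °C → rt; filter
Reagents that add atoms: none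
Why: Carbodiimide dehydration gives the anhydride without Z-to-E isomerisation.

Step 18
Reactants: 28 (1R,7R)-1-(tert-butyldimethylsilyloxy)longipin-3(12)-ene-7,14-diol; 30 angelic anhydride
Product: 32 (1R,7R)-7-acetoxy-14-angeloyloxy-1-(tert-butyldimethylsilyloxy)longipin-3(12)-ene, via lithium alkoxide 31 (not isolated)
Conditions: LiHMDS (2.1 equiv), THF, −78 °C; 30 (1.0 equiv), −78 → −30 °C; then Ac2O (3 equiv), −30 °C → rt
Reagents that add atoms: acetic anhydride CC(=O)OC(C)=O
Why: Alkoxide acylation, in which the less hindered primary alkoxide takes the angeloyl group (base-mediated, no nucleophilic catalyst, so the Z alkene is kept) and the remaining secondary alkoxide is then acetylated in the same flask.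

Step 19
Reactants: 32 (1R,7R)-7-acetoxy-14-angeloyloxy-1-(tert-butyldimethylsilyloxy)longipin-3(12)-ene
Product: 33 (1R,7R)-7-acetoxy-14-angeloyloxylongipin-3(12)-en-1-ol
Conditions: HF·pyridine, pyridine, THF, 0 °C → rt
Reagents that add atoms: none
Why: Fluoride-mediated desilylation under buffered conditions leaves both esters untouched.

Step 20
Reactants: 33 (1R,7R)-7-acetoxy-14-angeloyloxylongipin-3(12)-en-1-ol
Product: 35 (7R)-7-acetoxy-14-angeloyloxylongipin-2-en-1-one (target CNP0374220.2), via deconjugated enone 34 (not isolated)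
Conditions: Dess–Martin periodinane, CH2Cl2, rt; then DBU, rt
Reagents that add atoms: none
Why: Dess–Martin oxidation gives the β,γ-unsaturated ketone, and DBU moves the exocyclic double bond into conjugation through the C2 dienolate (the C11 bridgehead cannot enolise), giving the trisubstituted enone.

**Compound list**

1 | 3-methylbut-2-enoic acid | CC(C)=CC(=O)O | starting material
2 | tert-butyl 3-methylbut-2-enoate | CC(C)=CC(=O)OC(C)(C)C | intermediate
3 | lithium 1-tert-butoxy-3-methylbuta-1,3-dien-1-olate | [Li+].[O-]C(OC(C)(C)C)=CC(C)=C | intermediate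
4 | tert-butyl[(1-tert-butoxy-3-methylbuta-1,3-dien-1-yl)oxy]dimethylsilane (ketene acetal geometry not defined) | C=C(C)C=C(OC(C)(C)C)O[Si](C)(C)C(C)(C)C | intermediate
5 | but-2-yn-1-ol | CC#CCO | starting material
6 | (E)-3-(chlorozirconocenyl)but-2-enyl chlorozirconocene alkoxide | C/C(=C\CO[Zr](Cl)(C1C=CC=C1)C1C=CC=C1)[Zr](Cl)(C1C=CC=C1)C1C=CC=C1 | intermediate
7 | (E)-3-iodobut-2-en-1-ol | I/C(C)=C/CO | intermediate
8 | (E)-3-iodobut-2-enal | I/C(C)=C/C=O | intermediate
9 | tert-butyl (2E,5R,6E)-5-hydroxy-7-iodo-3-methylocta-2,6-dienoate | CC(C)(C)OC(=O)/C=C(\C)C[C@@H](O)/C=C(\C)I | intermediate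
10 | tert-butyldimethylsilyl (2E,5R,6E)-5-(tert-butyldimethylsilyloxy)-7-iodo-3-methylocta-2,6-dienoate | C[Si](C)(C(C)(C)C)OC(=O)/C=C(\C)C[C@@H](O[Si](C)(C)C(C)(C)C)/C=C(\C)I | intermediate
11 | (2E,5R,6E)-5-(tert-butyldimethylsilyloxy)-7-iodo-3-methylocta-2,6-dienoic acid (fragment A) | OC(=O)/C=C(\C)C[C@@H](O[Si](C)(C)C(C)(C)C)/C=C(\C)I | intermediate
12 | propanoyl chloride | CCC(Cl)=O | starting material
13 | (4S)-4-benzyl-3-propanoyl-1,3-oxazolidin-2-one | CCC(=O)N1[C@@H](Cc2ccccc2)COC1=O | intermediate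
14 | acrolein | C=CC=O | starting material
15 | (Z)-dibutylboron enolate of 13 | C/C=C(\OB(CCCC)CCCC)N1[C@@H](Cc2ccccc2)COC1=O | intermediate
16 | (4S)-4-benzyl-3-[(2S,3R)-3-hydroxy-2-methylpent-4-enoyl]-1,3-oxazolidin-2-one | C=C[C@@H](O)[C@H](C)C(=O)N1[C@@H](Cc2ccccc2)COC1=O | intermediate
17 | methyl (2S,3R)-3-hydroxy-2-methylpent-4-enoate | C=C[C@@H](O)[C@H](C)C(=O)OC | intermediate
18 | methyl (2S,3R)-2-methyl-3-(triethylsilyloxy)pent-4-enoate (fragment B) | C=C[C@@H](O[Si](CC)(CC)CC)[C@H](C)C(=O)OC | intermediate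
19 | methyl (2S,3R)-5-(9-borabicyclo[3.3.1]nonan-9-yl)-2-methyl-3-(triethylsilyloxy)pentanoate | C1CC2CCCC(C1)B2CC[C@@H](O[Si](CC)(CC)CC)[C@H](C)C(=O)OC | intermediate
20 | (2E,5R,6E,10R,11S)-5-(tert-butyldimethylsilyloxy)-12-methoxy-3,7,11-trimethyl-12-oxo-10-(triethylsilyloxy)dodeca-2,6-dienoic acid | OC(=O)/C=C(\C)C[C@@H](O[Si](C)(C)C(C)(C)C)/C=C(\C)CC[C@@H](O[Si](CC)(CC)CC)[C@H](C)C(=O)OC | intermediate
21 | acid chloride of 20 | ClC(=O)/C=C(\C)C[C@@H](O[Si](C)(C)C(C)(C)C)/C=C(\C)CC[C@@H](O[Si](CC)(CC)CC)[C@H](C)C(=O)OC | intermediate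
22 | vinylketene from 21 (C3 methylidene; ketene at C1) | O=C=CC(=C)C[C@@H](O[Si](C)(C)C(C)(C)C)/C=C(\C)CC[C@@H](O[Si](CC)(CC)CC)[C@H](C)C(=O)OC | intermediate
23 | methyl (2S,3R)-5-[(1S,4R,5S,7S)-4-(tert-butyldimethylsilyloxy)-7-methyl-2-methylidene-6-oxobicyclo[3.1.1]heptan-7-yl]-2-methyl-3-(triethylsilyloxy)pentanoate; OTBS on the side of the carbonyl bridge; side chain on C7 pointing to the carbonyl bridge | O=C1[C@H]2C(=C)C[C@@H](O[Si](C)(C)C(C)(C)C)[C@@H]1[C@@]2(C)CC[C@@H](O[Si](CC)(CC)CC)[C@H](C)C(=O)OC | intermediate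
24 | lithium C5 alkoxide of the tricyclic aldol adduct | COC(=O)[C@]1(C)[C@]2([O-])[C@H]3C(=C)C[C@@H](O[Si](C)(C)C(C)(C)C)[C@@H]2[C@@]3(C)CC[C@H]1O[Si](CC)(CC)CC.[Li+] | intermediate
25 | methyl (1R,7R)-1-(tert-butyldimethylsilyloxy)-5-(methoxyoxalyloxy)-7-(triethylsilyloxy)longipin-3(12)-en-14-oate; C6 methyl cis to the C7 oxygen | COC(=O)[C@]1(C)[C@]2(OC(=O)C(=O)OC)[C@H]3C(=C)C[C@@H](O[Si](C)(C)C(C)(C)C)[C@@H]2[C@@]3(C)CC[C@H]1O[Si](CC)(CC)CC | intermediate
26 | methyl (1R,7R)-1-(tert-butyldimethylsilyloxy)-7-(triethylsilyloxy)longipin-3(12)-en-14-oate | COC(=O)[C@]1(C)[C@@H]2[C@H]3C(=C)C[C@@H](O[Si](C)(C)C(C)(C)C)[C@@H]2[C@@]3(C)CC[C@H]1O[Si](CC)(CC)CC | intermediate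
27 | (1R,7R)-1-(tert-butyldimethylsilyloxy)-7-(triethylsilyloxy)longipin-3(12)-en-14-ol | OC[C@]1(C)[C@@H]2[C@H]3C(=C)C[C@@H](O[Si](C)(C)C(C)(C)C)[C@@H]2[C@@]3(C)CC[C@H]1O[Si](CC)(CC)CC | intermediate
28 | (1R,7R)-1-(tert-butyldimethylsilyloxy)longipin-3(12)-ene-7,14-diol | OC[C@]1(C)[C@@H]2[C@H]3C(=C)C[C@@H](O[Si](C)(C)C(C)(C)C)[C@@H]2[C@@]3(C)CC[C@H]1O | intermediate
29 | angelic acid ((Z)-2-methylbut-2-enoic acid) | C/C=C(/C)C(=O)O | starting material
30 | angelic anhydride | C/C=C(/C)C(=O)OC(=O)/C(C)=C\C | intermediate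
31 | lithium C7 alkoxide of the C14 mono-angelate | C/C=C(/C)C(=O)OC[C@]1(C)[C@@H]2[C@H]3C(=C)C[C@@H](O[Si](C)(C)C(C)(C)C)[C@@H]2[C@@]3(C)CC[C@H]1[O-].[Li+] | intermediate
32 | (1R,7R)-7-acetoxy-14-angeloyloxy-1-(tert-butyldimethylsilyloxy)longipin-3(12)-ene | C/C=C(/C)C(=O)OC[C@]1(C)[C@@H]2[C@H]3C(=C)C[C@@H](O[Si](C)(C)C(C)(C)C)[C@@H]2[C@@]3(C)CC[C@H]1OC(C)=O | intermediate
33 | (1R,7R)-7-acetoxy-14-angeloyloxylongipin-3(12)-en-1-ol | C/C=C(/C)C(=O)OC[C@]1(C)[C@@H]2[C@H]3C(=C)C[C@@H](O)[C@@H]2[C@@]3(C)CC[C@H]1OC(C)=O | intermediate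
34 | (7R)-7-acetoxy-14-angeloyloxylongipin-3(12)-en-1-one | C/C=C(/C)C(=O)OC[C@]1(C)[C@@H]2[C@H]3C(=C)CC(=O)[C@@H]2[C@@]3(C)CC[C@H]1OC(C)=O | intermediate
35 | (7R)-7-acetoxy-14-angeloyloxylongipin-2-en-1-one (CNP0374220.2) | C/C=C(/C)C(=O)OC[C@]1(C)[C@@H]2[C@H]3C(C)=CC(=O)[C@@H]2[C@@]3(C)CC[C@H]1OC(C)=O | target

**Step count**

Total steps: 20.
Longest linear sequence: 13 steps (3, 4, 5, 6, 11, 12, 13, 14, 15, 16, 18, 19, 20; the branches through steps 1–2 and through steps 7–10 are equally long).

**Three steps most likely to fail**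

Step 12 is the least certain. The ketene can dimerise, the allylic silyloxy group slows attack on the alkene, and the face selectivity rests on a conformational argument. The fallback sets out from acid 20 and replaces the ketene by a keteniminium ion. Amide coupling with pyrrolidine gives the pyrrolidine amide F1. Tf2O and 2,4,6-collidine in 1,2-dichloroethane then generate the more electrophilic vinylketeniminium salt, which cyclises at lower temperature to the cyclobutaniminium triflate F2. Aqueous NaHCO3 hydrolysis returns to the route at ketone 23.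

Step 13 can fail by retro-aldol, by loss of silanolate from the β-silyloxy enolate, by incomplete acylation of the hindered aldolate, or by giving the wrong C6 epimer. The fallback sets out from ketone 23 and uses a Lewis-acid aldol with an open transition state instead of the lithium enolate. LDA in the presence of TMSCl (in situ quench) gives the ketene silyl acetal F3. TiCl4 in CH2Cl2 at −78 °C then effects an intramolecular Mukaiyama aldol, and work-up gives the tertiary alcohol F4, with no free alkoxide at any point. Acylation with methyl chlorooxoacetate and DMAP returns to the route at oxalate 25.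

Step 14 can fail because the very hindered oxalate may propagate the radical chain poorly. The fallback sets out from oxalate 25 and cleaves the tertiary C–O bond from a tethered thiocarbonyl group. LiAlH4 reduces both ester groups to give the 1,3-diol F5, and 1,1'-thiocarbonyldiimidazole closes the cyclic thionocarbonate F6. Bu3SnH and AIBN then break the tertiary C–O bond selectively (Barton deoxygenation of a cyclic thionocarbonate), and K2CO3 in MeOH frees the primary alcohol. This returns to the route at alcohol 27, so step 15 is not needed.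

Further compounds
F1 | step 12 | pyrrolidine amide of acid 20 | O=C(/C=C(\C)C[C@@H](O[Si](C)(C)C(C)(C)C)/C=C(\C)CC[C@@H](O[Si](CC)(CC)CC)[C@H](C)C(=O)OC)N1CCCC1
F2 | step 12 | cyclobutaniminium triflate (pyrrolidinium analogue of 23) | [O-]S(=O)(=O)C(F)(F)F.C1CC[N+](C1)=C1[C@H]2C(=C)C[C@@H](O[Si](C)(C)C(C)(C)C)[C@@H]1[C@@]2(C)CC[C@@H](O[Si](CC)(CC)CC)[C@H](C)C(=O)OC
F3 | step 13 | methyl trimethylsilyl ketene acetal of 23 | O=C1[C@H]2C(=C)C[C@@H](O[Si](C)(C)C(C)(C)C)[C@@H]1[C@@]2(C)CC[C@@H](O[Si](CC)(CC)CC)C(C)=C(OC)O[Si](C)(C)C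
F4 | step 13 | methyl (1R,7R)-1-(tert-butyldimethylsilyloxy)-5-hydroxy-7-(triethylsilyloxy)longipin-3(12)-en-14-oate | COC(=O)[C@]1(C)[C@]2(O)[C@H]3C(=C)C[C@@H](O[Si](C)(C)C(C)(C)C)[C@@H]2[C@@]3(C)CC[C@H]1O[Si](CC)(CC)CC
F5 | step 14 | (1R,7R)-1-(tert-butyldimethylsilyloxy)-7-(triethylsilyloxy)longipin-3(12)-ene-5,14-diol | OC[C@]1(C)[C@]2(O)[C@H]3C(=C)C[C@@H](O[Si](C)(C)C(C)(C)C)[C@@H]2[C@@]3(C)CC[C@H]1O[Si](CC)(CC)CC
F6 | step 14 | cyclic 5,14-thionocarbonate of F5 | O4C[C@]1(C)[C@]2(OC4=S)[C@H]3C(=C)C[C@@H](O[Si](C)(C)C(C)(C)C)[C@@H]2[C@@]3(C)CC[C@H]1O[Si](CC)(CC)CC
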